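**Assumption:** the target, 2-(3,5-diiodo-4-methoxyphenyl)acetamide, has no stereocentre and is achiral, so no stereocontrol is needed.

## Retrosynthetic overview

1. Target 5 is disconnected at two C–O bonds at once, the aryl O–CH3 bond and the amide C=O bond. Both are traced to one molecule of methanol split across the nitrile and the phenol of 2 (Pinner imidate, then methyl transfer from imidate oxygen to phenoxide oxygen).
2. Compound 2 is disconnected at its two C–I bonds to 2-(4-hydroxyphenyl)acetonitrile 1 and an electrophilic iodine source.
3. No ring is formed. The benzene ring and the ArCH2–C bond are bought with 1.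

## Route

**Step 1**
Reactants: 1 2-(4-hydroxyphenyl)acetonitrile
Product: 2 2-(4-hydroxy-3,5-diiodophenyl)acetonitrile
Conditions: NIS (2.1 equiv), TsOH·H2O (10 mol %), MeCN, 0 °C to rt, dark, 3 h; aqueous Na2S2O3 wash, recrystallise
Reagents that add atoms: N-iodosuccinimide, O=C1CCC(=O)N1I
Why: Electrophilic aromatic iodination, in which the free phenol directs both iodine atoms to its two ortho positions because the para position is blocked by the CH2CN group; no stereocentre is formed.

**Step 2**
Reactants: 2 2-(4-hydroxy-3,5-diiodophenyl)acetonitrile
Product: 5 2-(3,5-diiodo-4-methoxyphenyl)acetamide, via imidate hydrochloride 3 (not isolated), via free imidate 4 (not isolated)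
Conditions: first HCl (4 M in 1,4-dioxane, 5 equiv), MeOH (1.5 equiv), CH2Cl2, 0 °C, 16 h, then evaporate at or below 25 °C; then 2,4,6-collidine (1.1 equiv), Bu4NI (10 mol %), 4 Å molecular sieves, dry MeCN, sealed tube, 50 °C, 12 h
Reagents that add atoms: methanol, CO
Why: Proposed new method: a Pinner reaction adds methanol to the nitrile to give imidate hydrochloride 3, and the hindered base then releases imidate 4, whose conjugate acid (pKa about 6.5 to 7) is matched to the 2,6-diiodophenol (pKa about 6.5), so a large share sits as an iminium phenoxide ion pair; the phenoxide oxygen of one molecule then attacks the O-methyl carbon of another in an SN2 step, directly or with iodide as a catalytic methyl shuttle, and expels the neutral primary amide, so one methanol gives its oxygen to the amide carbonyl and its methyl group to the aryl ether; the closest known reaction types are the Pinner cleavage of imidate hydrochlorides to amide plus alkyl chloride and acid-promoted O-alkylation by alkyl imidates, and no stereocentre is formed.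

## Compound list

1 | 2-(4-hydroxyphenyl)acetonitrile (4-hydroxybenzyl cyanide) | N#CCc1ccc(O)cc1 | starting material
2 | 2-(4-hydroxy-3,5-diiodophenyl)acetonitrile | N#CCc1cc(I)c(O)c(I)c1 | intermediate
3 | methyl 2-(4-hydroxy-3,5-diiodophenyl)ethanimidate hydrochloride (Pinner salt, not isolated) | COC(=[NH2+])Cc1cc(I)c(O)c(I)c1.[Cl-] | intermediate
4 | methyl 2-(4-hydroxy-3,5-diiodophenyl)ethanimidate (free base, in equilibrium with its iminium phenoxide form, not isolated) | COC(=N)Cc1cc(I)c(O)c(I)c1 | intermediate
5 | 2-(3,5-diiodo-4-methoxyphenyl)acetamide | COc1c(I)cc(CC(N)=O)cc1I | target

## Step count and risks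

Total step count: 2. Longest linear sequence: 2 steps.

The route has only two steps, so both are ranked, the more doubtful first.

**Step 2 (the proposed new step).** The main risks are:
- hydrolysis of 3 or 4 to the methyl ester by traces of water;
- self-condensation of imidate 4 (amidine or triazine formation);
- loss of methanol back to nitrile 2;
- incomplete methyl transfer, which leaves the hydroxy amide.

The fallback uses known chemistry and sets out from compound 2. The phenol is O-methylated by a Williamson reaction (MeI, K2CO3, acetone, rt) to give 2-(3,5-diiodo-4-methoxyphenyl)acetonitrile F1. The nitrile is then hydrated with alkaline peroxide (H2O2, K2CO3, DMSO, rt), which comes back to the route at compound 5.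

**Step 1.** The main risks are a mixture of mono- and di-iodide that is hard to separate, and side reactions of NIS with the benzylic nitrile. The fallback sets out from compound 1 and changes the order, so that the ring is iodinated at the amide stage as a water-soluble phenoxide and the Pinner chemistry is given up. The nitrile is first hydrated (concentrated HCl, 40 °C) to 2-(4-hydroxyphenyl)acetamide F2. This is iodinated in water (I2, KI, aqueous NH3, rt, then acidify) to give 2-(4-hydroxy-3,5-diiodophenyl)acetamide F3, which precipitates. F3 is O-methylated (MeI, K2CO3, DMF, rt), which comes back to the route at compound 5.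

## Further compounds

F1 | step 2 | 2-(3,5-diiodo-4-methoxyphenyl)acetonitrile | COc1c(I)cc(CC#N)cc1I
F2 | step 1 | 2-(4-hydroxyphenyl)acetamide | NC(=O)Cc1ccc(O)cc1
F3 | step 1 | 2-(4-hydroxy-3,5-diiodophenyl)acetamide | NC(=O)Cc1cc(I)c(O)c(I)c1
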